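The easy step comes first: in each flask we ask which charge is the smaller, and what the runs say about it.

| flask | starting material | coupling partner | remark | time |
|---|---|---|---|---|
| teal | 0.050 M | 0.095 M | run made earlier |  |
| grey | 0.20 M | 0.095 M | run made earlier |  |
| flask | 0.10 M | 0.0950 M |  | 6.0 h |

- teal (time / h: target / %, starting material / %): 0.0833: 30.1, 69.8; 0.200: 49.6, 47.0; 0.417: 58.7, 29.5; 1.00: 47.1, 14.4; 2.50: 25.9, 5.4; 6.00: 12.4, 1.3
- grey (time / h: target / %, starting material / %): 0.0833: 23.2, 75.7; 0.200: 28.0, 66.0; 0.417: 24.1, 59.6; 1.00: 15.5, 54.4; 2.50: 7.0, 52.8; 6.00: 2.5, 52.3

(standard deviation of a reading: 0.5 percentage points)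

- the best time, 6.0 h at the latest, for target
- the amount of target, in percent of the starting material charged, at that time

In the grey run the starting material reads 52.3 % at 6.00 h, so 0.0954 M of it has gone, as much as the 0.095 M of coupling partner charged. One partner therefore takes one starting material, and the smaller charge is the limiting reagent. So we hold each peak against that charge. Teal, limited by its starting material, reads 58.7 % at 0.417 h. Grey, limited by its partner, reads 58.9 % at 0.200 h. Together they give 58.8 %, our peak share: the highest target over the charge of the limiting reagent.

There are two ways to the new flask. The peak share, applied to the limiting partner of the new flask, gives 55.9 %. The starting material charge of the new flask is also the geometric mean of teal and grey at the same partner charge, and the same mean of their peak readings gives 0.0405 M, which is 40.5 %, at about 0.289 h. The first way stands higher, and we take it for the one that cheats, because its share was read with the other reagent at 1.90 and 2.11 times the limiting one, whereas the new flask has 1.05. We commit to the second.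

The forecast gives 41 % at 0.4 h, “sensibly between teal and grey in both percent and molarity”, an amount close to ours at a later hour. The flask gives 42.8 % at 0.306 h.

    starting material + coupling partner ⇌ target + released group (K = 2.50, k = 0.860 L mol⁻¹ min⁻¹)
    coupling partner → decomposed reagent (k = 0.00150 min⁻¹)
    starting material → decomposition product (k = 7.50 × 10⁻⁵ min⁻¹)
    target + released group → side product (k = 0.510 L mol⁻¹ min⁻¹)

At that time 41.6 % of the coupling partner's own charge is still there. The flask's peak share comes to 45.0 %, lower than the runs'. A neighbour charged with 0.17 M of starting material has its reagents 1.79 to one, against 1.90 and 2.11 in the earlier runs; the peak share gives it 32.9 %, and it reaches 31.5 %.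

The earlier runs and the new flask are calculated from invented constants, noise included.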